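## Retrosynthetic overview
1. Target 17 ⇒ allylic chloride 15. The methacrylate enters last by SN2, so no protecting group is needed.
2. 15 ⇒ diene 14 by ring-closing metathesis. Ring A (the cyclohexene with the tetrasubstituted C5=C6) is formed last.
3. 14 ⇒ enal 5 + silylmethyl butenolide 13. This is the key C4–C3a bond. The butenolide β-carbon, normally an acceptor, acts as a β-lactonyl (homoenolate-type, d3) donor toward an aldehyde carbon, and C4 and C3a are set from C7a.
4. 13 ⇒ ring-closing metathesis (ring B, the lactone, is formed first) of the ester of (R)-dienol 9 and silyl acid 11. Dienol 9 comes from acrolein and 3-chloro-2-(chloromethyl)prop-1-ene by asymmetric allylation.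
5. 5 ⇒ (S)-citronellal, which supplies the side-chain stereocentre, by α-methylenation, alkene cleavage with selective reduction, and acetylation.

Assumption: the SMILES is read literally as a trans-fused lactone (3aR,7aR), a 4S carbinol cis to the C3a–C3 bond, and an (S) side-chain centre. Compounds 1, 6, 7, 10 and 16 are bought.

## Route

Step 1
Reactants: 1 (S)-citronellal
Product: 2 (3S)-3,7-dimethyl-2-methylideneoct-6-enal
Conditions: 37 % aq HCHO (1.2 equiv), pyrrolidine (10 mol %), propionic acid (10 mol %), iPrOH, 45 °C
Reagents that add atoms: formaldehyde, C=O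
Why: Amine/acid-catalysed Mannich-type α-methylenation (the enamine of 1 adds to the formaldehyde-derived iminium ion, then the amine is eliminated); the stereocentre sits β to the carbonyl, is never enolised and is carried over as (S).

Step 2
Reactants: 2 (3S)-3,7-dimethyl-2-methylideneoct-6-enal
Product: 4 (3S)-6-hydroxy-3-methyl-2-methylidenehexanal, via dialdehyde 3 (not isolated)
Conditions: O3 (1.0 equiv, TLC control), CH2Cl2/MeOH 1:1, −78 °C; Me2S, −78 °C → rt; recool, NaBH4 (0.3 equiv), −78 °C
Reagents that add atoms: ozone, [O-][O+]=O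
Why: Chemoselective ozonolysis followed by chemoselective borohydride reduction: electrophilic ozone takes the electron-rich trisubstituted alkene long before the acceptor-substituted one, and at −78 °C a saturated aldehyde is reduced much faster than a conjugated one, so only the new formyl group of 3 becomes CH2OH; no stereocentre is touched.

Step 3
Reactants: 4 (3S)-6-hydroxy-3-methyl-2-methylidenehexanal
Product: 5 (4S)-5-formyl-4-methylhex-5-en-1-yl acetate
Conditions: Ac2O (1.2 equiv), pyridine, CH2Cl2, 0 °C
Reagents that add atoms: acetic anhydride, CC(=O)OC(C)=O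
Why: Plain O-acetylation of the only hydroxyl group; short contact at 0 °C keeps the amine from adding to the enal.

Step 4
Reactants: 6 acrolein; 7 3-chloro-2-(chloromethyl)prop-1-ene
Product: 9 (3R)-5-(chloromethyl)hexa-1,5-dien-3-ol, via trimethylsilyl ether 8 (not isolated)
Conditions: CrCl2 (10 mol %), chiral tridentate 1,8-bis(4-isopropyloxazolin-2-yl)carbazole ligand (12 mol %, antipode giving Re-face attack), iPr2NEt (30 mol %), Mn powder (2 equiv), Me3SiCl (2 equiv), 7 (4 equiv), THF, 0 °C; then 1 M HCl, THF, 0 °C
Reagents that add atoms: chlorotrimethylsilane, C[Si](C)(C)Cl (its silyl group is in 8 only)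
Why: Catalytic asymmetric Nozaki–Hiyama–Kishi allylation: divalent chromium (recycled by Mn) inserts into one allylic C–Cl bond, the ligand-bound allyl donor adds 1,2 to acrolein through a closed chair and the ligand selects the Re face, which sets the (R) carbinol (future C7a); silylation turns the catalyst over and keeps the alkoxide from displacing the second chloride.

Step 5
Reactants: 10 ethyl 2-[(trimethylsilyl)methyl]prop-2-enoate
Product: 11 2-[(trimethylsilyl)methyl]prop-2-enoic acid
Conditions: LiOH (1.5 equiv), THF/H2O, rt; 1 M HCl to pH 4, 0 °C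
Reagents that add atoms: lithium hydroxide, [Li+].[OH-]
Why: Ester saponification; the allylsilane is stable to base, and only mild acidification is used so that protodesilylation is avoided.

Step 6
Reactants: 9 (3R)-5-(chloromethyl)hexa-1,5-dien-3-ol; 11 2-[(trimethylsilyl)methyl]prop-2-enoic acid
Product: 12 (3R)-5-(chloromethyl)hexa-1,5-dien-3-yl 2-[(trimethylsilyl)methyl]prop-2-enoate
Conditions: DCC (1.1 equiv), DMAP (5 mol %), CH2Cl2, 0 °C → rt
Reagents that add atoms: none
Why: Steglich esterification; the carbinol C–O bond is not broken, so the (R) centre is retained.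

Step 7
Reactants: 12 (3R)-5-(chloromethyl)hexa-1,5-dien-3-yl 2-[(trimethylsilyl)methyl]prop-2-enoate
Product: 13 (5R)-5-[2-(chloromethyl)prop-2-en-1-yl]-3-[(trimethylsilyl)methyl]furan-2(5H)-one
Conditions: second-generation Grubbs catalyst (5 mol %), CH2Cl2 (0.01 M), reflux
Reagents that add atoms: none
Why: Ring-closing metathesis: ruthenium loads on the monosubstituted vinyl group and closes onto the acrylate alkene to give the trisubstituted butenolide (ring B); the chloromethyl-substituted alkene could only give a cyclobutene or a much slower tetrasubstituted six-ring and stays out; the stereocentre is untouched.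

Step 8
Reactants: 5 (4S)-5-formyl-4-methylhex-5-en-1-yl acetate; 13 (5R)-5-[2-(chloromethyl)prop-2-en-1-yl]-3-[(trimethylsilyl)methyl]furan-2(5H)-one
Product: 14 (4S)-5-{(S)-[(2R,3R)-2-[2-(chloromethyl)prop-2-en-1-yl]-4-methylidene-5-oxooxolan-3-yl](hydroxy)methyl}-4-methylhex-5-en-1-yl acetate
Conditions: BF3·OEt2 (2.0 equiv), CH2Cl2, −78 → −40 °C; aq NaHCO3
Reagents that add atoms: none
Why: Proposed new method: the C–Si bond raises the π-HOMO by hyperconjugation so that the butenolide β-carbon, normally an acceptor, attacks the BF3-activated aldehyde as a β-lactonyl (homoenolate-type, d3) donor in an SE2′ sense, and loss of Me3SiF from the β-silyl cation unveils the α-methylene lactone directly; the aldehyde approaches anti to the C5 side arm (C3a set trans to C7a) and the open antiperiplanar transition state of the ring-locked (E)-type allylsilane gives the syn carbinol (4S); closest known reaction type: Hosomi–Sakurai addition of 2-(alkoxycarbonyl)allylsilanes and -stannanes to aldehydes.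

Step 9
Reactants: 14 (4S)-5-{(S)-[(2R,3R)-2-[2-(chloromethyl)prop-2-en-1-yl]-4-methylidene-5-oxooxolan-3-yl](hydroxy)methyl}-4-methylhex-5-en-1-yl acetate
Product: 15 (4S)-4-[(3aR,4S,7aR)-6-(chloromethyl)-4-hydroxy-3-methylidene-2-oxo-2,3,3a,4,7,7a-hexahydro-1-benzofuran-5-yl]pentyl acetate
Conditions: RuCl2[1,3-bis(2-methylphenyl)imidazolidin-2-ylidene](=CH-C6H4-2-OiPr) (2 × 5 mol %), 1,4-benzoquinone (10 mol %), toluene (0.005 M), 100 °C, argon sparge
Reagents that add atoms: none
Why: Ring-closing metathesis to a tetrasubstituted cyclohexene (ring A) with a sterically reduced carbene ligand made for such closures; the two arms are held vicinal on the lactone, the free allylic hydroxyl helps, the electron-poor lactone methylene could only give a cyclobutene or an anti-Bredt bridged ring, and loss of ethene drives the reaction; all four stereocentres are spectators.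

Step 10
Reactants: 15 (4S)-4-[(3aR,4S,7aR)-6-(chloromethyl)-4-hydroxy-3-methylidene-2-oxo-2,3,3a,4,7,7a-hexahydro-1-benzofuran-5-yl]pentyl acetate; 16 sodium methacrylate
Product: 17 [(3aR,4S,7aR)-5-[(2S)-5-acetyloxypentan-2-yl]-4-hydroxy-3-methylidene-2-oxo-3a,4,7,7a-tetrahydro-1-benzofuran-6-yl]methyl 2-methylprop-2-enoate (target)
Conditions: 16 (1.5 equiv), BHT (trace), DMF, 45 °C
Reagents that add atoms: none
Why: SN2 displacement of a primary allylic chloride by a carboxylate; SN2′ attack would have to hit the fully substituted C5, the C4 hydroxyl is trans to the CH2Cl across the alkene and cannot cyclise, and the weakly basic carboxylate leaves the acetate, the lactone and the stereocentres alone.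

## Compound list
1 | (S)-citronellal, (3S)-3,7-dimethyloct-6-enal | O=CC[C@@H](C)CCC=C(C)C | starting material
2 | (3S)-3,7-dimethyl-2-methylideneoct-6-enal | C=C(C=O)[C@@H](C)CCC=C(C)C | intermediate
3 | (3S)-3-methyl-2-methylidenehexanedial | C=C(C=O)[C@@H](C)CCC=O | intermediate (not isolated)
4 | (3S)-6-hydroxy-3-methyl-2-methylidenehexanal | C=C(C=O)[C@@H](C)CCCO | intermediate
5 | (4S)-5-formyl-4-methylhex-5-en-1-yl acetate | C=C(C=O)[C@@H](C)CCCOC(C)=O | intermediate
6 | acrolein | C=CC=O | starting material
7 | 3-chloro-2-(chloromethyl)prop-1-ene | C=C(CCl)CCl | starting material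
8 | {[(3R)-5-(chloromethyl)hexa-1,5-dien-3-yl]oxy}trimethylsilane | C=C[C@H](O[Si](C)(C)C)CC(=C)CCl | intermediate (not isolated)
9 | (3R)-5-(chloromethyl)hexa-1,5-dien-3-ol | C=C[C@H](O)CC(=C)CCl | intermediate
10 | ethyl 2-[(trimethylsilyl)methyl]prop-2-enoate | C=C(C[Si](C)(C)C)C(=O)OCC | starting material
11 | 2-[(trimethylsilyl)methyl]prop-2-enoic acid | C=C(C[Si](C)(C)C)C(=O)O | intermediate
12 | (3R)-5-(chloromethyl)hexa-1,5-dien-3-yl 2-[(trimethylsilyl)methyl]prop-2-enoate | C=C[C@H](OC(=O)C(=C)C[Si](C)(C)C)CC(=C)CCl | intermediate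
13 | (5R)-5-[2-(chloromethyl)prop-2-en-1-yl]-3-[(trimethylsilyl)methyl]furan-2(5H)-one | O=C1O[C@H](CC(=C)CCl)C=C1C[Si](C)(C)C | intermediate
14 | (4S)-5-{(S)-[(2R,3R)-2-[2-(chloromethyl)prop-2-en-1-yl]-4-methylidene-5-oxooxolan-3-yl](hydroxy)methyl}-4-methylhex-5-en-1-yl acetate | C=C([C@@H](C)CCCOC(C)=O)[C@@H](O)[C@H]1C(=C)C(=O)O[C@@H]1CC(=C)CCl | intermediate
15 | (4S)-4-[(3aR,4S,7aR)-6-(chloromethyl)-4-hydroxy-3-methylidene-2-oxo-2,3,3a,4,7,7a-hexahydro-1-benzofuran-5-yl]pentyl acetate | ClCC1=C([C@@H](C)CCCOC(C)=O)[C@@H](O)[C@H]2C(=C)C(=O)O[C@@H]2C1 | intermediate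
16 | sodium methacrylate | C=C(C)C(=O)[O-].[Na+] | starting material
17 | [(3aR,4S,7aR)-5-[(2S)-5-acetyloxypentan-2-yl]-4-hydroxy-3-methylidene-2-oxo-3a,4,7,7a-tetrahydro-1-benzofuran-6-yl]methyl 2-methylprop-2-enoate | C=C(C)C(=O)OCC1=C([C@@H](C)CCCOC(C)=O)[C@@H](O)[C@H]2C(=C)C(=O)O[C@@H]2C1 | target

## Totals and risks
Total step count: 10.
Longest linear sequence: 6 steps (4, 6, 7, 8, 9, 10, or equally 1, 2, 3, 8, 9, 10).

**Step 8 (silane too weak a donor, or poor syn/anti control at C4).**
- The fallback sets out from 9 (with 5) and comes back at 14. It replaces the Lewis-acid open-transition-state addition by a metal-mediated Barbier coupling followed by redox correction of the carbinol.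
- Compound 9 is esterified with purchased 2-(bromomethyl)acrylic acid (DCC) to the 2-(bromomethyl)acrylate ester F1.
- F1 is closed with second-generation Grubbs catalyst to the bromomethyl butenolide F2.
- F2 is coupled with 5 by indium powder in THF/H2O. The allylic chloride is too unreactive to compete.
- The ring-locked (E)-type allylindium reacts through a closed chair, still anti to the C5 arm, and is expected to give mainly the C4-epimeric carbinol F3.
- Dess–Martin periodinane (buffered, 0 °C) turns F3, or any C4 mixture, into the cross-conjugated ketone F4.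
- Me-CBS (in the antipode that leads to the (S) carbinol) with catecholborane at −78 °C, with the alkenyl arm acting as the large group and hydride going to the Re face, returns 14.

**Step 9 (closure of a tetrasubstituted alkene flanked by a secondary alkyl group and a carbinol).**
- The fallback sets out from 14 and comes back at 15. It gives up the protecting-group-free ruthenium closure for a masked carbinol and a high-oxidation-state early-metal alkylidene, which copes better with hindered 1,1-disubstituted dienes but does not tolerate a free OH.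
- Et3SiCl and imidazole give the triethylsilyl ether of 14 F5.
- Mo(=CHCMe2Ph)(=N-2,6-iPr2C6H3)[OCMe(CF3)2]2 (20 mol %, benzene, 60 °C) closes F5 to the triethylsilyl ether of 15 F6.
- HF·pyridine (THF, 0 °C) then frees 15.

**Step 4 (enantioselectivity with the small aldehyde acrolein and a new allyl donor).**
- The fallback sets out from 6 and 7 and comes back at 9. It replaces asymmetric catalysis by resolution.
- Indium powder in THF/H2O with excess 7 gives the racemic dienol F7.
- Immobilised Candida antarctica lipase B with vinyl acetate in hexane acylates the enantiomer that carries the vinyl group in the medium-size pocket, giving the (S)-acetate F8.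
- (R)-9 is left unreacted and is separated by chromatography at slightly above 50 % conversion.

## Further compounds
F1 | step 8 | (3R)-5-(chloromethyl)hexa-1,5-dien-3-yl 2-(bromomethyl)prop-2-enoate | C=C[C@H](OC(=O)C(=C)CBr)CC(=C)CCl
F2 | step 8 | (5R)-3-(bromomethyl)-5-[2-(chloromethyl)prop-2-en-1-yl]furan-2(5H)-one | O=C1O[C@H](CC(=C)CCl)C=C1CBr
F3 | step 8 | (R)-carbinol epimer of 14, (4S)-5-{(R)-[(2R,3R)-2-[2-(chloromethyl)prop-2-en-1-yl]-4-methylidene-5-oxooxolan-3-yl](hydroxy)methyl}-4-methylhex-5-en-1-yl acetate | C=C([C@@H](C)CCCOC(C)=O)[C@H](O)[C@H]1C(=C)C(=O)O[C@@H]1CC(=C)CCl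
F4 | step 8 | (4S)-5-{[(2R,3S)-2-[2-(chloromethyl)prop-2-en-1-yl]-4-methylidene-5-oxooxolan-3-yl]carbonyl}-4-methylhex-5-en-1-yl acetate | C=C([C@@H](C)CCCOC(C)=O)C(=O)[C@H]1C(=C)C(=O)O[C@@H]1CC(=C)CCl
F5 | step 9 | O-triethylsilyl ether of 14 | C=C([C@@H](C)CCCOC(C)=O)[C@@H](O[Si](CC)(CC)CC)[C@H]1C(=C)C(=O)O[C@@H]1CC(=C)CCl
F6 | step 9 | O-triethylsilyl ether of 15 | ClCC1=C([C@@H](C)CCCOC(C)=O)[C@@H](O[Si](CC)(CC)CC)[C@H]2C(=C)C(=O)O[C@@H]2C1
F7 | step 4 | racemic 5-(chloromethyl)hexa-1,5-dien-3-ol | C=CC(O)CC(=C)CCl
F8 | step 4 | (3S)-5-(chloromethyl)hexa-1,5-dien-3-yl acetate | C=C[C@@H](OC(C)=O)CC(=C)CCl
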